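Ring A numbering: C1 aroyl, C2 OH, C4 OMe, C5 propyl chain.

1. Hardest point: ring A is 1,2,4,5-tetrasubstituted, carries two different carbon arms, and only one of the molecule's four phenolic oxygens is methylated. Acylating a preformed diarylpropane would have to fight for regiocontrol and O-differentiation.
2. Cuts: the carbonyl C–ring B bond and the chain C3–ring C bond, not the bonds to ring A. Both cuts release the same 4-oxygenated phenyl group and leave the C11 core 5-allyl-2-hydroxy-4-methoxybenzaldehyde.
3. Enabling feature: rings B and C are identical 4-hydroxyphenyl rings bound through C1. The free C2–OH of ring A lies ortho to the carbonyl carbon and can steer palladium into a formyl C–H bond. The arms on C1 and C5 are meta and cannot react with each other.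
4. Forward order: ring A is bought with OH and OMe already differentiated, and C5 is brominated and then allylated. One aryl iodide (two equivalents) is then joined in one flask to the formyl carbon (two electrophilic carbons united through an acylpalladium) and to the allyl terminus (chain completed).
5. One hydrogenation then saturates the chain and frees both outer phenols. No ring is formed at any stage.
6. Stereochemistry: none to set. The only stereoelement on the way, an E alkene, is erased in the last step.

Key step: step 3

Assumption: the SMILES holds no stereocentre and no stereogenic double bond, so the target is achiral and the request for a single enantiomer calls for no stereocontrol.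

Step 1
Reactants: 1 2-hydroxy-4-methoxybenzaldehyde
Product: 2 5-bromo-2-hydroxy-4-methoxybenzaldehyde
Conditions: Br2 (1.0 equiv), CH2Cl2, 0 °C to rt
Reagents that add atoms: bromine, BrBr
Why: Electrophilic aromatic bromination should go to C5, which is para to the C2 hydroxyl, ortho to the C4 methoxy group and, unlike C3, not flanked by two substituents, while the formyl group is left alone in the anhydrous medium.

Step 2
Reactants: 2 5-bromo-2-hydroxy-4-methoxybenzaldehyde; 3 allyltributylstannane
Product: 4 5-allyl-2-hydroxy-4-methoxybenzaldehyde
Conditions: Pd(PPh3)4 (5 mol %), toluene, 100 °C
Reagents that add atoms: allyltributylstannane 3, C=CC[Sn](CCCC)(CCCC)CCCC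
Why: Stille coupling (oxidative addition into C5–Br, transmetalation, reductive elimination) should give the allylarene with phenol and aldehyde unprotected, because the allylstannane, unlike allylboron or allylzinc reagents, does not add to a formyl group on its own.

Step 3
Reactants: 4 5-allyl-2-hydroxy-4-methoxybenzaldehyde; 5 1-(benzyloxy)-4-iodobenzene (2.3 equiv)
Product: 7 [4-(benzyloxy)phenyl]{5-[(E)-3-(4-benzyloxyphenyl)prop-2-en-1-yl]-2-hydroxy-4-methoxyphenyl}methanone, via Heck monoarylation product 6 (not isolated)
Conditions: PdCl2 (10 mol %), LiCl (40 mol %), Na2CO3 (4 equiv), DMF, 100 °C, N2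
Reagents that add atoms: 1-(benzyloxy)-4-iodobenzene 5, Ic1ccc(OCc2ccccc2)cc1
Why: Oxidative addition of Pd(0) into the C–I bond of 5 gives one arylpalladium(II) species that feeds two known cycles on the two arms of 4, which sit meta on ring A (C1 and C5) and so cannot cyclise onto each other. On the allyl arm a Mizoroki–Heck reaction takes place: syn carbopalladation puts the aryl group on the unsubstituted terminal carbon and syn β-hydride elimination gives the E-1,3-diarylpropene 6. On the formyl arm the hydroxyl-directed palladium-catalysed formyl C–H arylation of salicylaldehydes with aryl iodides takes place: the C2 phenoxide replaces halide on arylpalladium and holds the metal next to the formyl C–H, a five-membered acyl(aryl)oxapalladacycle forms with transfer of the proton to carbonate, and reductive elimination makes the carbonyl–ring B bond, so that two electrophilic carbons are joined through an acylpalladium. No ring is closed and no stereocentre is formed, and the geometry and position of the double bond (β-hydride elimination toward either benzylic CH2) are without consequence because step 4 saturates the chain. The step needs terminal over internal alkene arylation (secured by the monosubstituted, electronically unbiased alkene under halide-rich ligand-free palladium), formyl over aromatic C–H cleavage (secured by the ortho phenoxide of ring A), and no third arylation (secured by the low reactivity of the 1,2-disubstituted alkene and by keeping 5 only slightly above two equivalents). Both cycles run in the same medium (chloride-stabilised palladium, carbonate, DMF, about 100 °C), which is why one flask should serve.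

Step 4
Reactants: 7 [4-(benzyloxy)phenyl]{5-[(E)-3-(4-benzyloxyphenyl)prop-2-en-1-yl]-2-hydroxy-4-methoxyphenyl}methanone
Product: 8 (4-hydroxyphenyl){2-hydroxy-5-[3-(4-hydroxyphenyl)propyl]-4-methoxyphenyl}methanone (target)
Conditions: H2 (1 atm), 10 % Pd/C, EtOAc–EtOH, rt, stopped after uptake of 3 equiv H2
Reagents that add atoms: none
Why: Heterogeneous catalytic hydrogenation should saturate the disubstituted alkene and cleave both aryl benzyl ethers by hydrogenolysis in one operation, while the aryl methyl ether and the diaryl ketone, deactivated by the hydrogen-bonded ortho hydroxyl and two para oxygen donors, should persist.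

Compound list
1 | 2-hydroxy-4-methoxybenzaldehyde | COc1ccc(C=O)c(O)c1 | starting material
2 | 5-bromo-2-hydroxy-4-methoxybenzaldehyde | COc1cc(O)c(C=O)cc1Br | intermediate
3 | allyltributylstannane | C=CC[Sn](CCCC)(CCCC)CCCC | starting material
4 | 5-allyl-2-hydroxy-4-methoxybenzaldehyde | COc1cc(O)c(C=O)cc1CC=C | intermediate
5 | 1-(benzyloxy)-4-iodobenzene | Ic1ccc(OCc2ccccc2)cc1 | starting material
6 | 5-[(E)-3-(4-benzyloxyphenyl)prop-2-en-1-yl]-2-hydroxy-4-methoxybenzaldehyde (Heck monoarylation product) | COc1cc(O)c(C=O)cc1C/C=C/c1ccc(OCc2ccccc2)cc1 | intermediate
7 | [4-(benzyloxy)phenyl]{5-[(E)-3-(4-benzyloxyphenyl)prop-2-en-1-yl]-2-hydroxy-4-methoxyphenyl}methanone | COc1cc(O)c(C(=O)c2ccc(OCc3ccccc3)cc2)cc1C/C=C/c1ccc(OCc2ccccc2)cc1 | intermediate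
8 | (4-hydroxyphenyl){2-hydroxy-5-[3-(4-hydroxyphenyl)propyl]-4-methoxyphenyl}methanone | COc1cc(O)c(C(=O)c2ccc(O)cc2)cc1CCCc1ccc(O)cc1 | target

Total step count: 4
Longest linear sequence: 4 steps (1 → 2 → 4 → 7 → 8)

Steps most likely to fail

Step 3. The two catalytic cycles may not keep pace. Four processes are of concern:
- Palladium hydride released by the Heck cycle may move the allyl double bond into conjugation with ring A before arylation.
- Insertion may place the aryl group on the internal alkene carbon.
- A third arylation of the new disubstituted alkene may set in while the slower formyl C–H arylation is still running.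
- The acylpalladium intermediate may decarbonylate.

The fallback sets out from 4 and builds the two bonds separately by known, non-Heck chemistry. Olefin cross-metathesis of 4 with commercial 1-(benzyloxy)-4-vinylbenzene (second-generation ruthenium benzylidene catalyst, CH2Cl2, 40 °C) should give 6, now isolated. Addition of commercial 4-(benzyloxy)phenylmagnesium bromide (2.2 equiv, THF, 0 °C; the first equivalent is consumed by the phenol) to the formyl group should give the racemic benzhydrol [4-(benzyloxy)phenyl]{5-[(E)-3-(4-benzyloxyphenyl)prop-2-en-1-yl]-2-hydroxy-4-methoxyphenyl}methanol F1. Oxidation of the doubly benzylic alcohol with MnO2 (CH2Cl2, rt) brings the sequence back to the route at 7.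

Step 2. The acidic phenol may protodestannylate the allylstannane, palladium may catalyse transfer of the allyl group to the formyl carbon, and the allyl double bond may migrate into conjugation at 100 °C.

The fallback sets out from 2 and drops the allyl core, bringing in the C3 chain with ring C already attached. 1-Allyl-4-(benzyloxy)benzene F2 is made from commercial 4-(benzyloxy)phenylmagnesium bromide and allyl bromide (THF, 0 °C to rt). It is coupled with 2 in a Mizoroki–Heck reaction (Pd(OAc)2, P(o-tol)3, NaOAc, DMF, 110 °C), in which double-bond migration is harmless. The sequence comes back to the route at 6, which is isolated and then exposed to the conditions of step 3 with only 1.2 equiv of 5 to give 7.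

Step 4. Slow hydrogenolysis of the second benzyl ether may force long exposure to hydrogen. During that time, reduction of the diaryl ketone and subsequent benzylic C–O hydrogenolysis may set in.

The fallback sets out from 7 and avoids catalytic hydrogenation altogether. Diimide (2-nitrobenzenesulfonyl hydrazide, Et3N, CH2Cl2, rt) should saturate only the alkene to give [4-(benzyloxy)phenyl]{5-[3-(4-benzyloxyphenyl)propyl]-2-hydroxy-4-methoxyphenyl}methanone F3. Lewis-acid debenzylation with BCl3 and pentamethylbenzene as cation scavenger (CH2Cl2, −78 °C) should then free both phenols. It should leave the methyl ether, which is para and not ortho to the carbonyl, untouched. The sequence comes back to the route at 8.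

Further compounds
F1 | step 3 | [4-(benzyloxy)phenyl]{5-[(E)-3-(4-benzyloxyphenyl)prop-2-en-1-yl]-2-hydroxy-4-methoxyphenyl}methanol (racemic) | COc1cc(O)c(C(O)c2ccc(OCc3ccccc3)cc2)cc1C/C=C/c1ccc(OCc2ccccc2)cc1
F2 | step 2 | 1-allyl-4-(benzyloxy)benzene | C=CCc1ccc(OCc2ccccc2)cc1
F3 | step 4 | [4-(benzyloxy)phenyl]{5-[3-(4-benzyloxyphenyl)propyl]-2-hydroxy-4-methoxyphenyl}methanone | COc1cc(O)c(C(=O)c2ccc(OCc3ccccc3)cc2)cc1CCCc1ccc(OCc2ccccc2)cc1
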